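**Plan**
- Retrosynthesis: the C2–O and C3–O bonds of the catechol are cut first, leading back to a C2–C3 aryne of the chain benzoate. This works because the two hydroxyls sit on neighbouring carbons of the benzene ring, directly beside the ester-bearing C1, so one aryne can receive both oxygens.
- Next cuts: the ester C(acyl)–O bond (Mitsunobu), the C15–C16 bond of the chain (copper-catalysed alkyl–alkyl coupling), and on the arene the C1–CO2H and C3–Si bonds (carboxylation, retro-Brook shift).
- Forward: the chain alcohol is made from ω-pentadecalactone and (S)-1-bromo-2-methylbutane (steps 1–4), and the silyl salicylic acid from 2,6-dibromophenol (steps 5–7). The chain is joined to the arene in step 8, followed by triflation (step 9), aryne bis-oxygenation (step 10) and N–O cleavage (step 11). No ring is formed; the benzene ring is bought.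
- Stereochemistry: the single stereocentre, C17 (S), is bought in (S)-1-bromo-2-methylbutane and is never at a reacting carbon.

Key step: step 10

Remark: the first aminoxyl radical is taken to attack the aryne carbon remote from the ester (C3); attack at C2 would give the regioisomeric radical and the same product.

**Route**

Step 1
Reactants: 1 ω-pentadecalactone (oxacyclohexadecan-2-one)
Product: 2 methyl 15-hydroxypentadecanoate
Conditions: MeOH, H2SO4 (cat.), reflux
Reagents that add atoms: methanol, CO
Why: Acid-catalysed transesterification (methanolysis) of a strain-free macrolactone in a large excess of methanol should lie on the side of the open-chain hydroxy ester.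

Step 2
Reactants: 2 methyl 15-hydroxypentadecanoate
Product: 3 methyl 15-bromopentadecanoate
Conditions: CBr4, PPh3, CH2Cl2, 0 °C to rt
Reagents that add atoms: carbon tetrabromide, BrC(Br)(Br)Br
Why: Appel bromination of an unhindered primary alcohol proceeds under neutral conditions that leave the methyl ester alone.

Step 3
Reactants: 4 (S)-1-bromo-2-methylbutane; 3 methyl 15-bromopentadecanoate
Product: 6 methyl (S)-17-methylnonadecanoate, via (S)-2-methylbutylmagnesium bromide 5 (not isolated)
Conditions: 4, Mg turnings, THF, 40 °C; then added slowly to 3, Li2CuCl4 (3 mol %), NMP (4 equiv), THF, 0 °C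
Reagents that add atoms: none
Why: Kochi-type copper-catalysed cross-coupling of a primary alkyl Grignard reagent with a primary alkyl bromide, run with N-methylpyrrolidone so that C–C coupling outruns addition to the ester; the stereocentre is β to magnesium, takes no part and is carried over unchanged.

Step 4
Reactants: 6 methyl (S)-17-methylnonadecanoate
Product: 7 (S)-17-methylnonadecan-1-ol
Conditions: LiAlH4, THF, 0 °C to rt; H2O/aq. NaOH work-up
Reagents that add atoms: none
Why: Hydride reduction of a methyl ester to the primary alcohol, with no other reducible group in the molecule.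

Step 5
Reactants: 8 2,6-dibromophenol
Product: 9 (2,6-dibromophenoxy)trimethylsilane
Conditions: (Me3Si)2NH, THF, reflux; evaporation
Reagents that add atoms: hexamethyldisilazane, C[Si](C)(C)N[Si](C)(C)C
Why: O-silylation of a phenol with hexamethyldisilazane gives only ammonia as by-product, so the crude silyl ether can be used directly.

Step 6
Reactants: 9 (2,6-dibromophenoxy)trimethylsilane
Product: 12 2-bromo-6-(trimethylsilyl)phenol, via (2-bromo-6-lithiophenoxy)trimethylsilane 10 (not isolated), via lithium 2-bromo-6-(trimethylsilyl)phenoxide 11 (not isolated)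
Conditions: n-BuLi (1.05 equiv), THF, −78 °C to rt; sat. aq. NH4Cl
Reagents that add atoms: none
Why: Bromine–lithium exchange at one of the two equivalent C–Br bonds is followed by the anionic 1,3 O-to-C silyl shift (retro-Brook rearrangement), the standard entry to ortho-silyl phenols; the phenoxide formed disfavours a second exchange.

Step 7
Reactants: 12 2-bromo-6-(trimethylsilyl)phenol
Product: 16 2-hydroxy-3-(trimethylsilyl)benzoic acid, via sodium 2-bromo-6-(trimethylsilyl)phenoxide 13 (not isolated), via sodium 2-lithio-6-(trimethylsilyl)phenoxide 14 (not isolated), via lithium sodium 2-oxido-3-(trimethylsilyl)benzoate 15 (not isolated)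
Conditions: NaH (1.1 equiv), THF, 0 °C; t-BuLi (2.1 equiv), −78 °C; CO2 (dry gas), −78 °C to rt; cold 1 M HCl to pH 3
Reagents that add atoms: carbon dioxide, O=C=O
Why: Sodium hydride first converts the phenol into its sodium phenoxide, bromine–lithium exchange with two equivalents of t-BuLi then gives the aryllithium, whose carbon–lithium bond is carboxylated by CO2 (the classical route from ortho-bromophenols to salicylic acids); brief cold acidification should spare the aryl–silicon bond.

Step 8
Reactants: 16 2-hydroxy-3-(trimethylsilyl)benzoic acid; 7 (S)-17-methylnonadecan-1-ol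
Product: 17 (S)-17-methylnonadecyl 2-hydroxy-3-(trimethylsilyl)benzoate
Conditions: PPh3, DIAD, THF, 0 °C to rt
Reagents that add atoms: none
Why: Mitsunobu esterification, in which the carboxylic acid, far more acidic than the flanked and hydrogen-bonded phenol, is the pronucleophile that displaces the activated primary alcohol at the non-stereogenic C1 of the chain under neutral conditions.

Step 9
Reactants: 17 (S)-17-methylnonadecyl 2-hydroxy-3-(trimethylsilyl)benzoate
Product: 18 (S)-17-methylnonadecyl 2-(trifluoromethanesulfonyloxy)-3-(trimethylsilyl)benzoate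
Conditions: Tf2O, pyridine, CH2Cl2, 0 °C to rt
Reagents that add atoms: trifluoromethanesulfonic anhydride, O=S(=O)(OS(=O)(=O)C(F)(F)F)C(F)(F)F
Why: O-sulfonylation of a phenol with triflic anhydride and pyridine is the usual last step to an ortho-silylaryl triflate and is routine both for salicylate esters and for ortho-silyl phenols.

Step 10
Reactants: 18 (S)-17-methylnonadecyl 2-(trifluoromethanesulfonyloxy)-3-(trimethylsilyl)benzoate; 19 TEMPO (2,2,6,6-tetramethylpiperidin-1-oxyl), the molecule that adds first
Product: 22 (S)-17-methylnonadecyl 2,3-bis(2,2,6,6-tetramethylpiperidin-1-yloxy)benzoate, via (S)-17-methylnonadecyl 2,3-didehydrobenzoate 20 (not isolated), via C2 sigma-aryl radical 21 (not isolated)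
Conditions: TEMPO (5 equiv), CsF (3 equiv), MeCN/PhCF3 (2:1), rt
Reagents that add atoms: 2,2,6,6-tetramethylpiperidin-1-oxyl (second molecule of TEMPO 19, which traps radical 21), CC1(C)CCCC(C)(C)N1[O]
Why: Fluoride attacks the trimethylsilyl group at C3 of 18 and the C2 triflate leaves in a 1,2-elimination (Kobayashi aryne generation), which unveils the C2–C3 aryne 20 under neutral conditions that touch neither the ester nor the remote C17 stereocentre. One aminoxyl radical adds to the strained in-plane π bond, at the less hindered C3, to give the σ-aryl radical 21, and this is caught close to the diffusion limit by a second aminoxyl radical, so that the C2–O and C3–O bonds both form in the same flask and two molecules of TEMPO end up in the product. The closest known reaction type is the 1,2-bis-aminoxylation of arynes released from 2-(trimethylsilyl)aryl triflates with TEMPO. No ring closes and no stereocentre is created, so neither a mode of closure nor a controlling element is involved. Regiochemistry is irrelevant because both aryne carbons end up with the same substituent; what is needed is chemoselective capture of 21 by TEMPO in preference to hydrogen abstraction, fluoride addition or aryne oligomerisation, and the large excess of the persistent radical in solvents without weak C–H bonds should secure it. The ester prefers the s-cis form, which keeps its O–CH2 hydrogens out of reach of the C2 radical, and the trifluorotoluene co-solvent keeps the lipophilic chain in solution.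

Step 11
Reactants: 22 (S)-17-methylnonadecyl 2,3-bis(2,2,6,6-tetramethylpiperidin-1-yloxy)benzoate
Product: 23 Gentiside G, (S)-17-methylnonadecyl 2,3-dihydroxybenzoate
Conditions: Zn dust, AcOH/THF/H2O (3:1:1), 50 °C, argon
Reagents that add atoms: none
Why: Dissolving-metal reduction with zinc in acetic acid cleaves both aryl-O–N bonds of the aryloxyamines and releases the two phenols, while the ester and the saturated chain are inert.

**Compound list**
1 | ω-pentadecalactone (oxacyclohexadecan-2-one) | O=C1CCCCCCCCCCCCCCO1 | starting material
2 | methyl 15-hydroxypentadecanoate | COC(=O)CCCCCCCCCCCCCCO | intermediate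
3 | methyl 15-bromopentadecanoate | COC(=O)CCCCCCCCCCCCCCBr | intermediate
4 | (S)-1-bromo-2-methylbutane | CC[C@H](C)CBr | starting material
5 | (S)-2-methylbutylmagnesium bromide | CC[C@H](C)C[Mg]Br | intermediate (not isolated)
6 | methyl (S)-17-methylnonadecanoate | CC[C@H](C)CCCCCCCCCCCCCCCC(=O)OC | intermediate
7 | (S)-17-methylnonadecan-1-ol | CC[C@H](C)CCCCCCCCCCCCCCCCO | intermediate
8 | 2,6-dibromophenol | Oc1c(Br)cccc1Br | starting material
9 | (2,6-dibromophenoxy)trimethylsilane | C[Si](C)(C)Oc1c(Br)cccc1Br | intermediate
10 | (2-bromo-6-lithiophenoxy)trimethylsilane | C[Si](C)(C)Oc1c(Br)cccc1[Li] | intermediate (not isolated)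
11 | lithium 2-bromo-6-(trimethylsilyl)phenoxide | [Li+].[O-]c1c(Br)cccc1[Si](C)(C)C | intermediate (not isolated)
12 | 2-bromo-6-(trimethylsilyl)phenol | Oc1c(Br)cccc1[Si](C)(C)C | intermediate
13 | sodium 2-bromo-6-(trimethylsilyl)phenoxide | [Na+].[O-]c1c(Br)cccc1[Si](C)(C)C | intermediate (not isolated)
14 | sodium 2-lithio-6-(trimethylsilyl)phenoxide | [Na+].[O-]c1c([Li])cccc1[Si](C)(C)C | intermediate (not isolated)
15 | lithium sodium 2-oxido-3-(trimethylsilyl)benzoate | [Li+].[Na+].[O-]C(=O)c1cccc([Si](C)(C)C)c1[O-] | intermediate (not isolated)
16 | 2-hydroxy-3-(trimethylsilyl)benzoic acid | OC(=O)c1cccc([Si](C)(C)C)c1O | intermediate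
17 | (S)-17-methylnonadecyl 2-hydroxy-3-(trimethylsilyl)benzoate | CC[C@H](C)CCCCCCCCCCCCCCCCOC(=O)c1cccc([Si](C)(C)C)c1O | intermediate
18 | (S)-17-methylnonadecyl 2-(trifluoromethanesulfonyloxy)-3-(trimethylsilyl)benzoate | CC[C@H](C)CCCCCCCCCCCCCCCCOC(=O)c1cccc([Si](C)(C)C)c1OS(=O)(=O)C(F)(F)F | intermediate
19 | TEMPO (2,2,6,6-tetramethylpiperidin-1-oxyl) | CC1(C)CCCC(C)(C)N1[O] | starting material
20 | (S)-17-methylnonadecyl 2,3-didehydrobenzoate (C2–C3 aryne) | CC[C@H](C)CCCCCCCCCCCCCCCCOC(=O)C1=CC=CC#C1 | intermediate (not isolated)
21 | (S)-17-methylnonadecyl 3-(2,2,6,6-tetramethylpiperidin-1-yloxy)benzoate C2 σ-radical | CC[C@H](C)CCCCCCCCCCCCCCCCOC(=O)c1cccc(ON2C(C)(C)CCCC2(C)C)[c]1 | intermediate (not isolated)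
22 | (S)-17-methylnonadecyl 2,3-bis(2,2,6,6-tetramethylpiperidin-1-yloxy)benzoate | CC[C@H](C)CCCCCCCCCCCCCCCCOC(=O)c1cccc(ON2C(C)(C)CCCC2(C)C)c1ON3C(C)(C)CCCC3(C)C | intermediate
23 | Gentiside G, (S)-17-methylnonadecyl 2,3-dihydroxybenzoate | CC[C@H](C)CCCCCCCCCCCCCCCCOC(=O)c1cccc(O)c1O | target

**Step count**
Total steps: 11. Longest linear sequence: 8 steps (steps 1–4, then 8–11). The arene branch (steps 5–7) joins at step 8.

**Steps most likely to fail**

Step 10. Crowding by the neighbouring ester may slow capture of the σ-aryl radical by the second aminoxyl radical, so that hydrogen abstraction, fluoride addition to the aryne or aryne oligomerisation takes over. The fallback leaves the aryne and sets out from alcohol 7. Esterification of 7 with purchased 2,3-bis(benzyloxy)benzoic acid F1 (EDC·HCl, DMAP, CH2Cl2, rt) should give (S)-17-methylnonadecyl 2,3-bis(benzyloxy)benzoate F2. Hydrogenolysis of both benzyl ethers (H2, Pd/C, EtOAc, rt) would then come back to the route at 23.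

Step 7. Bromine–lithium exchange on the electron-rich phenoxide may stay incomplete, or the trimethylsilyl group may be lost by protodesilylation during acidification of the salicylic acid. The fallback avoids both the organolithium and the free acid and sets out from bromophenol 12 and alcohol 7. Palladium-catalysed alkoxycarbonylation (Pd(OAc)2, Xantphos, CO 1 atm, Et3N, toluene, 90 °C) should insert CO into the C–Br bond and trap the acylpalladium species with 7. This makes no new compound (F0), passes over 16 and step 8, and comes back to the route at ester 17.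

Step 3. Addition of the Grignard reagent to the methyl ester, and homocoupling, may compete with the cross-coupling. The fallback removes the ester before the C–C bond is made and sets out from bromo ester 3. Reduction with i-Bu2AlH (CH2Cl2, −78 to 0 °C) should give 15-bromopentadecan-1-ol F3. Protection with 3,4-dihydro-2H-pyran and PPTS (cat.) in CH2Cl2 should give 2-[(15-bromopentadecyl)oxy]tetrahydro-2H-pyran F4. Coupling of F4 with Grignard reagent 5 (Li2CuCl4 cat., THF, −10 °C to rt) should give 2-{[(S)-17-methylnonadecyl]oxy}tetrahydro-2H-pyran F5. Acetal cleavage (PPTS, MeOH, 50 °C) then comes back to the route at alcohol 7, passing over 6 and step 4.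

**Further compounds**
F1 | step 10 | 2,3-bis(benzyloxy)benzoic acid (purchased) | OC(=O)c1cccc(OCc2ccccc2)c1OCc3ccccc3
F2 | step 10 | (S)-17-methylnonadecyl 2,3-bis(benzyloxy)benzoate | CC[C@H](C)CCCCCCCCCCCCCCCCOC(=O)c1cccc(OCc2ccccc2)c1OCc3ccccc3
F0 | step 7 | none | none
F3 | step 3 | 15-bromopentadecan-1-ol | OCCCCCCCCCCCCCCCBr
F4 | step 3 | 2-[(15-bromopentadecyl)oxy]tetrahydro-2H-pyran (racemic at the acetal carbon) | BrCCCCCCCCCCCCCCCOC1CCCCO1
F5 | step 3 | 2-{[(S)-17-methylnonadecyl]oxy}tetrahydro-2H-pyran (both epimers at the acetal carbon) | CC[C@H](C)CCCCCCCCCCCCCCCCOC1CCCCO1
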